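**Plan**
- Retrosynthetic cuts, in order: C15=C16 (Wittig, butenolide phosphonium salt plus enal); C12–C13 (B-alkyl Suzuki–Miyaura coupling with a Z-vinyl iodide); C11=C12 (methylenation of a C11 lactol); C5–C6 and C6–C7 of ring B (one CO); C9–C10 and C9–C5 (intramolecular carbene addition).
- Enabling feature: ring B (C5–C6–C7–C8–C9–C10) is a cyclohexene whose C8=C9 alkene adjoins the cis C10–C5 bond. It is therefore a cis-fused cyclopropane (C9, C10, C5) bearing an isopropenyl group (C8=C7), with one carbon (C6, from CO) inserted between C5 and C7.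
- Forward order: ring A by annulation; cyclopropane from a diazo ester tethered through O–C1; ring B by carbonylative (5+1) expansion; removal of the C1 and C6 oxygens; chain by Suzuki coupling; butenolide by Wittig; desilylation.
- Stereochemistry: C1 (CBS reduction) steers the tethered carbene to one face of C10=C5 and so fixes C5 and C10 (cis). The C10–C5 bond survives the expansion and C1 is then deoxygenated. 13E comes from trans-hydroalumination/iodination and stereoretentive coupling, 15E from the stabilised ylide.

Key step: step 6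

Remark: atom labels follow labdane numbering (ring A = C1–C5 and C10; ring B = C5–C10; chain C11–C16). The SMILES of the target defines a cis ring fusion, (5R,10S), and that compound is made.

**Route**

Step 1
Reactants: 1 isobutyraldehyde; 2 ethyl vinyl ketone (pent-1-en-3-one)
Product: 5 2,4,4-trimethylcyclohex-2-en-1-one, via 2,2-dimethyl-5-oxoheptanal 3 (not isolated), via 3-hydroxy-2,4,4-trimethylcyclohexan-1-one 4 (not isolated)
Conditions: H2SO4 (cat.), toluene, 50 °C then reflux (Dean–Stark)
Reagents that add atoms: none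
Why: Acid-catalysed Michael addition of the aldehyde enol to the enone followed by intramolecular aldol condensation (Robinson-type annulation) is the standard entry to 4,4-dimethylcyclohex-2-enones, and the ethyl ketone supplies the 2-methyl group (the future CH3 on C10).

Step 2
Reactants: 5 2,4,4-trimethylcyclohex-2-en-1-one
Product: 6 (S)-2,4,4-trimethylcyclohex-2-en-1-ol
Conditions: (R)-2-methyl-CBS-oxazaborolidine (10 mol%), BH3·SMe2, THF, −20 °C; aqueous work-up
Reagents that add atoms: none
Why: Corey–Bakshi–Shibata reduction gives 1,2-hydride delivery to the enone, and with the methyl-bearing alkene arm as the large group the (R)-catalyst should set C1 as S, by analogy with aryl alkyl ketones.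

Step 3
Reactants: 6 (S)-2,4,4-trimethylcyclohex-2-en-1-ol; 7 3-methylbut-3-enoic acid
Product: 8 (S)-2,4,4-trimethylcyclohex-2-en-1-yl 3-methylbut-3-enoate
Conditions: DCC, DMAP (5 mol%), CH2Cl2, 0 °C
Reagents that add atoms: none
Why: Steglich esterification at 0 °C with little DMAP should acylate the secondary allylic alcohol without moving the β,γ-alkene of the acid into conjugation and without touching C1.

Step 4
Reactants: 8 (S)-2,4,4-trimethylcyclohex-2-en-1-yl 3-methylbut-3-enoate
Product: 9 (S)-2,4,4-trimethylcyclohex-2-en-1-yl 2-diazo-3-methylbut-3-enoate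
Conditions: p-ABSA, DBU, MeCN, 0 °C; used at once
Reagents that add atoms: 4-acetamidobenzenesulfonyl azide (p-ABSA), CC(=O)Nc1ccc(cc1)S(=O)(=O)N=[N+]=[N-]
Why: Regitz-type diazo transfer to the α-CH2 of a β,γ-unsaturated ester (activated by ester and allyl) is the usual way to vinyl diazo esters, and the product is carried on directly because it slowly closes to a pyrazole.

Step 5
Reactants: 9 (S)-2,4,4-trimethylcyclohex-2-en-1-yl 2-diazo-3-methylbut-3-enoate
Product: 10 vinylcyclopropane lactone 6,6,9-trimethyl-4-(prop-1-en-2-yl)-2-oxatricyclo[3.3.1.0(4,9)]nonan-3-one (labdane labels 1S,5R,10S; cyclopropane C9–C10–C5 syn to O–C1; isopropenyl on C9 exo)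
Conditions: Rh2(OAc)4 (1 mol%), CH2Cl2, rt, slow addition of 9
Reagents that add atoms: none
Why: Rhodium-carbenoid intramolecular cyclopropanation of an allylic vinyl diazo ester; the O–C1 tether can only deliver the carbene carbon C9 to the face of C10=C5 syn to the C1–O bond, which sets C10 and C5 (CH3-10 and H-5 cis, both anti to C9) and places the isopropenyl group exo on C9.

Step 6
Reactants: 10 vinylcyclopropane lactone; 11 carbon monoxide
Product: 12 keto lactone (labdane labels 1S,5R,10S; C6 ketone; C8=C9; lactone C11(=O)–O–C1; H-5 cis to CH3-10)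
Conditions: [Rh(CO)2Cl]2 (5 mol%), CO (1 atm), toluene, 90 °C
Reagents that add atoms: none
Why: Proposed new method: monovalent rhodium binds the exo isopropenyl group of 10 and inserts into the adjacent C9–C5 cyclopropane bond, giving a rhodacycle with a C5–Rh σ bond and a C9–C8–C7 allyl unit, after which CO inserts into the C5–Rh bond with retention and reductive elimination joins the acyl carbon C6 to C7; the closest known reaction type is the rhodium- or iron-mediated carbonylative (5+1) ring expansion of vinylcyclopropanes to cyclohex-3-enones, not yet shown on a ring-fused, fully substituted cyclopropane with an acyl group on the vinyl-bearing carbon. Ring B (C5–C6–C7–C8–C9–C10) closes by this C6–C7 reductive elimination from a six-membered acyl rhodacycle (formal (5+1) cycloaddition), and the allyl collapses to the C8=C9 alkene conjugated with the lactone carbonyl. No stereocenter is created: the C10–C5 bond is never broken and C5 keeps its configuration through insertion and CO migration, so the cis cyclopropane fusion becomes the cis ring fusion. The step needs cleavage of C9–C5 and not C9–C10, which is secured because C10 is quaternary and lies on the lactone-fused edge whereas C5 is a CH. The alkylrhodium at C5 has no β-hydrogen (C4 and C10 are quaternary), which closes the diene-forming side path, and the neutral conditions keep H-5 and the doubly activated C7 methylene from epimerising or shifting the alkene.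

Step 7
Reactants: 12 keto lactone
Product: 13 hydroxy lactol (C6–OH; C11 lactol; epimer mixture at C6 and C11)
Conditions: iBu2AlH (2.5 equiv), CH2Cl2, −78 °C; Rochelle salt work-up
Reagents that add atoms: none
Why: Hydride reduction at −78 °C takes the C6 ketone before it can enolise and stops the conjugated lactone at the lactol (aluminium hemiacetal stable in the cold); the new C6 and C11 centers are uncontrolled and both are erased later.

Step 8
Reactants: 13 hydroxy lactol
Product: 14 diene diol (1S,5R,10S; C1–OH and C6–OH; C8=C9; vinyl on C9; C6 epimers)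
Conditions: Ph3PCH3Br (5 equiv), KOtBu, THF, 0 °C → 40 °C
Reagents that add atoms: methyltriphenylphosphonium bromide, C[P+](c1ccccc1)(c1ccccc1)c1ccccc1.[Br-]
Why: Wittig methylenation of the open hydroxy-enal form of the lactol with excess ylide installs C12 as the C9 vinyl group and frees the C1 hydroxyl, without touching C5 or C10.

Step 9
Reactants: 14 diene diol
Product: 15 bis(S-methyl dithiocarbonate) of 14 (xanthates on O-1 and O-6)
Conditions: NaH, imidazole (cat.), CS2, THF, 0 °C → rt; then MeI
Reagents that add atoms: carbon disulfide, S=C=S; iodomethane, CI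
Why: Xanthate formation works on hindered secondary alkoxides and prepares both C–O bonds for Barton–McCombie deoxygenation, and neither xanthate is allylic so no sigmatropic shift is open.

Step 10
Reactants: 15 bis(xanthate)
Product: 16 (4aR,8aS)-1-ethenyl-2,5,5,8a-tetramethyl-3,4,4a,5,6,7,8,8a-octahydronaphthalene
Conditions: Bu3SnH (0.5 M), (PhSe)2 (10 mol%), AIBN, benzene, 80 °C
Reagents that add atoms: none
Why: Double Barton–McCombie deoxygenation in which benzeneselenol formed in the flask transfers hydrogen to the C1 and C6 radicals fast enough to outrun 3-exo closure onto C8=C9; both carbons become CH2, so the C1 stereocenter has done its work and C5 and C10 are untouched.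

Step 11
Reactants: 17 but-2-yne-1,4-diol
Product: 18 4-[(tert-butyldimethylsilyl)oxy]but-2-yn-1-ol
Conditions: TBSCl (1 equiv), imidazole, DMF, 0 °C, diol in threefold excess
Reagents that add atoms: tert-butyldimethylsilyl chloride, CC(C)(C)[Si](C)(C)Cl
Why: Statistical monosilylation of a symmetric diol used in excess gives the mono ether, and the excess diol is washed out with water.

Step 12
Reactants: 18 4-[(tert-butyldimethylsilyl)oxy]but-2-yn-1-ol
Product: 20 (Z)-4-[(tert-butyldimethylsilyl)oxy]-3-iodobut-2-en-1-ol, via cyclic vinylalanate 19 (not isolated)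
Conditions: NaAlH2(OCH2CH2OMe)2, THF, 0 °C; then I2, −78 °C
Reagents that add atoms: iodine, II
Why: Hydroxyl-directed trans-hydroalumination of the propargylic alcohol puts aluminium on C3 in a five-membered alanate (cis to CH2OH), and iodination with retention gives the Z iodide; the cold keeps the β-silyloxy group from eliminating.

Step 13
Reactants: 16 diene; 20 (Z)-vinyl iodide
Product: 22 (E)-3-{[(tert-butyldimethylsilyl)oxy]methyl}-5-[(4aR,8aS)-2,5,5,8a-tetramethyl-3,4,4a,5,6,7,8,8a-octahydronaphthalen-1-yl]pent-2-en-1-ol, via B-alkyl-9-BBN borane 21 (not isolated)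
Conditions: 9-BBN, THF, rt; then aq. Cs2CO3, 20, Pd(dppf)Cl2 (5 mol%), AsPh3, DMF, rt
Reagents that add atoms: none
Why: B-alkyl Suzuki–Miyaura coupling: 9-BBN adds boron only to the terminal vinyl carbon C12 (the tetrasubstituted C8=C9 is inert), and coupling retains the iodide geometry, so C12 ends cis to C15 (13E).

Step 14
Reactants: 22 allylic alcohol
Product: 23 (E)-3-{[(tert-butyldimethylsilyl)oxy]methyl}-5-[(4aR,8aS)-2,5,5,8a-tetramethyl-3,4,4a,5,6,7,8,8a-octahydronaphthalen-1-yl]pent-2-enal
Conditions: MnO2, CH2Cl2, rt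
Reagents that add atoms: none
Why: MnO2 oxidises only the allylic alcohol under neutral conditions and leaves the trisubstituted alkene geometry and the silyl ether intact.

Step 15
Reactants: 24 1,3-dihydroxyacetone (used as its commercial dimer); 25 ethyl (triphenylphosphoranylidene)acetate
Product: 27 4-(hydroxymethyl)furan-2(5H)-one, via ethyl 4-hydroxy-3-(hydroxymethyl)but-2-enoate 26 (not isolated)
Conditions: CH2Cl2, rt
Reagents that add atoms: none
Why: Wittig olefination of the ketone by the stabilised ylide gives an enoate in which one hydroxymethyl group is necessarily cis to the ester and lactonises spontaneously.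

Step 16
Reactants: 27 4-(hydroxymethyl)furan-2(5H)-one
Product: 28 4-(bromomethyl)furan-2(5H)-one
Conditions: CBr4, PPh3, CH2Cl2, 0 °C
Reagents that add atoms: carbon tetrabromide, BrC(Br)(Br)Br
Why: Appel bromination converts the primary allylic alcohol to the bromide under neutral conditions that the butenolide tolerates.

Step 17
Reactants: 28 4-(bromomethyl)furan-2(5H)-one
Product: 29 [(5-oxo-2,5-dihydrofuran-3-yl)methyl]triphenylphosphonium bromide
Conditions: PPh3, MeCN, 50 °C
Reagents that add atoms: triphenylphosphine, c1ccc(cc1)P(c1ccccc1)c1ccccc1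
Why: SN2 quaternisation of triphenylphosphine by the primary allylic bromide gives the Wittig salt.

Step 18
Reactants: 23 enal; 29 phosphonium bromide
Product: 31 4-[(1E,3E)-4-{[(tert-butyldimethylsilyl)oxy]methyl}-6-[(4aR,8aS)-2,5,5,8a-tetramethyl-3,4,4a,5,6,7,8,8a-octahydronaphthalen-1-yl]hexa-1,3-dien-1-yl]furan-2(5H)-one, via butenolide ylide 30 (not isolated)
Conditions: 29, NaN(SiMe3)2 (1.0 equiv per 29), THF, −78 °C; then 23, → rt
Reagents that add atoms: none
Why: Wittig olefination with a ylide stabilised through the butenolide carbonyl should give the E alkene at C15=C16, and one equivalent of base per salt leaves C5–H of the butenolide and the γ-positions of the enal alone.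

Step 19
Reactants: 31 silyl ether
Product: 32 4-[(1E,3E)-4-(hydroxymethyl)-6-[(4aR,8aS)-2,5,5,8a-tetramethyl-3,4,4a,5,6,7,8,8a-octahydronaphthalen-1-yl]hexa-1,3-dien-1-yl]furan-2(5H)-one (CNP0232848.3)
Conditions: HF·pyridine, pyridine, THF, 0 °C → rt
Reagents that add atoms: none
Why: Buffered fluoride cleavage of the primary allylic silyl ether is mild enough to spare the butenolide and the triene and touches no stereocenter.

**Compound list**

1 | isobutyraldehyde (2-methylpropanal) | CC(C)C=O | starting material
2 | ethyl vinyl ketone (pent-1-en-3-one) | CCC(=O)C=C | starting material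
3 | 2,2-dimethyl-5-oxoheptanal (Michael adduct, not isolated) | CCC(=O)CCC(C)(C)C=O | intermediate
4 | 3-hydroxy-2,4,4-trimethylcyclohexan-1-one (aldol, diastereomer mixture, not isolated) | CC1C(O)C(C)(C)CCC1=O | intermediate
5 | 2,4,4-trimethylcyclohex-2-en-1-one | CC1=CC(C)(C)CCC1=O | intermediate
6 | (S)-2,4,4-trimethylcyclohex-2-en-1-ol | O[C@H]1CCC(C)(C)C=C1C | intermediate
7 | 3-methylbut-3-enoic acid | CC(=C)CC(=O)O | starting material
8 | (S)-2,4,4-trimethylcyclohex-2-en-1-yl 3-methylbut-3-enoate | CC(=C)CC(=O)O[C@H]1CCC(C)(C)C=C1C | intermediate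
9 | (S)-2,4,4-trimethylcyclohex-2-en-1-yl 2-diazo-3-methylbut-3-enoate | CC(=C)C(=[N+]=[N-])C(=O)O[C@H]1CCC(C)(C)C=C1C | intermediate
10 | vinylcyclopropane lactone, 6,6,9-trimethyl-4-(prop-1-en-2-yl)-2-oxatricyclo[3.3.1.0(4,9)]nonan-3-one; labdane labels (1S,5R,10S); cyclopropane C9–C10–C5 on the face of the C1–O bond, CH3-10 and H-5 cis, isopropenyl on C9 exo (anti to ring A), lactone C11(=O)–O–C1 | O=C1O[C@H]2CCC(C)(C)[C@@H]3[C@@]2(C)[C@]13C(C)=C | intermediate
11 | carbon monoxide | [C-]#[O+] | starting material
12 | keto lactone, 3,6,6,8b-tetramethyl-5a,6,7,8,8a,8b-hexahydro-2H-naphtho[1,8-bc]furan-2,5(4H)-dione; labdane labels (1S,5R,10S); C6 ketone, C8=C9, lactone C11(=O)–O–C1, cis ring fusion | O=C1O[C@H]2CCC(C)(C)[C@H]3C(=O)CC(C)=C1[C@@]23C | intermediate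
13 | hydroxy lactol from 12 (C6–OH, C11 hemiacetal; (1S,5R,10S); mixture at C6 and C11) | OC1O[C@H]2CCC(C)(C)[C@H]3C(O)CC(C)=C1[C@@]23C | intermediate
14 | diene diol; labdane labels (1S,5R,10S); C1–OH, C6–OH (epimers), C8=C9, vinyl on C9, cis ring fusion | O[C@H]1CCC(C)(C)[C@H]2C(O)CC(C)=C(C=C)[C@@]12C | intermediate
15 | bis(S-methyl dithiocarbonate) of 14 (xanthates on O-1 and O-6) | CSC(=S)O[C@H]1CCC(C)(C)[C@H]2C(OC(=S)SC)CC(C)=C(C=C)[C@@]12C | intermediate
16 | (4aR,8aS)-1-ethenyl-2,5,5,8a-tetramethyl-3,4,4a,5,6,7,8,8a-octahydronaphthalene | CC1=C(C=C)[C@@]2(C)CCCC(C)(C)[C@H]2CC1 | intermediate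
17 | but-2-yne-1,4-diol | OCC#CCO | starting material
18 | 4-[(tert-butyldimethylsilyl)oxy]but-2-yn-1-ol | OCC#CCO[Si](C)(C)C(C)(C)C | intermediate
19 | cyclic vinylalanate, sodium 2,2-bis(2-methoxyethoxy)-3-{[(tert-butyldimethylsilyl)oxy]methyl}-2,5-dihydro-1,2-oxaaluminol-2-uide (not isolated) | [Na+].COCCO[Al-]1(OCCOC)OCC=C1CO[Si](C)(C)C(C)(C)C | intermediate
20 | (Z)-4-[(tert-butyldimethylsilyl)oxy]-3-iodobut-2-en-1-ol | OC/C=C(\I)CO[Si](C)(C)C(C)(C)C | intermediate
21 | B-alkyl-9-BBN borane, 9-{2-[(4aR,8aS)-2,5,5,8a-tetramethyl-3,4,4a,5,6,7,8,8a-octahydronaphthalen-1-yl]ethyl}-9-borabicyclo[3.3.1]nonane (not isolated) | CC1=C(CCB2C3CCCC2CCC3)[C@@]2(C)CCCC(C)(C)[C@H]2CC1 | intermediate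
22 | (E)-3-{[(tert-butyldimethylsilyl)oxy]methyl}-5-[(4aR,8aS)-2,5,5,8a-tetramethyl-3,4,4a,5,6,7,8,8a-octahydronaphthalen-1-yl]pent-2-en-1-ol | CC1=C(CC/C(=C\CO)CO[Si](C)(C)C(C)(C)C)[C@@]2(C)CCCC(C)(C)[C@H]2CC1 | intermediate
23 | (E)-3-{[(tert-butyldimethylsilyl)oxy]methyl}-5-[(4aR,8aS)-2,5,5,8a-tetramethyl-3,4,4a,5,6,7,8,8a-octahydronaphthalen-1-yl]pent-2-enal | CC1=C(CC/C(=C\C=O)CO[Si](C)(C)C(C)(C)C)[C@@]2(C)CCCC(C)(C)[C@H]2CC1 | intermediate
24 | 1,3-dihydroxyacetone (sold as the dimer) | OCC(=O)CO | starting material
25 | ethyl (triphenylphosphoranylidene)acetate | CCOC(=O)C=P(c1ccccc1)(c1ccccc1)c1ccccc1 | starting material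
26 | ethyl 4-hydroxy-3-(hydroxymethyl)but-2-enoate (not isolated) | CCOC(=O)C=C(CO)CO | intermediate
27 | 4-(hydroxymethyl)furan-2(5H)-one | O=C1OCC(CO)=C1 | intermediate
28 | 4-(bromomethyl)furan-2(5H)-one | O=C1OCC(CBr)=C1 | intermediate
29 | [(5-oxo-2,5-dihydrofuran-3-yl)methyl]triphenylphosphonium bromide | O=C1OCC(C[P+](c2ccccc2)(c2ccccc2)c2ccccc2)=C1.[Br-] | intermediate
30 | butenolide ylide, 4-[(triphenylphosphoranylidene)methyl]furan-2(5H)-one (not isolated) | O=C1OCC(C=P(c2ccccc2)(c2ccccc2)c2ccccc2)=C1 | intermediate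
31 | 4-[(1E,3E)-4-{[(tert-butyldimethylsilyl)oxy]methyl}-6-[(4aR,8aS)-2,5,5,8a-tetramethyl-3,4,4a,5,6,7,8,8a-octahydronaphthalen-1-yl]hexa-1,3-dien-1-yl]furan-2(5H)-one | CC1=C(CC/C(=C\C=C\C2=CC(=O)OC2)CO[Si](C)(C)C(C)(C)C)[C@@]2(C)CCCC(C)(C)[C@H]2CC1 | intermediate
32 | 4-[(1E,3E)-4-(hydroxymethyl)-6-[(4aR,8aS)-2,5,5,8a-tetramethyl-3,4,4a,5,6,7,8,8a-octahydronaphthalen-1-yl]hexa-1,3-dien-1-yl]furan-2(5H)-one (CNP0232848.3) | CC1=C(CC/C(=C\C=C\C2=CC(=O)OC2)CO)[C@@]2(C)CCCC(C)(C)[C@H]2CC1 | target

**Step count and risks**

Total: 19 steps. Longest linear sequence: 14 steps (steps 1–10, 13, 14, 18, 19).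

Steps most likely to fail:

1. Step 6 (carries the label "Proposed new method"). Oxidative addition may be too slow at the fully substituted cyclopropane, may take the C9–C10 bond instead of C9–C5, or the rhodacycle may collapse to a cyclopentene before CO is taken up. The fallback is a ketene (2+2) cycloaddition followed by a 1,3-acyl shift, both known reaction types; it sets out from 8 and comes back at 12. Deprotonation of 8 (LiN(iPr)2, THF, −78 °C) and carboxylation with CO2 should give the malonic half ester F1. Oxalyl chloride (cat. DMF, CH2Cl2, 0 °C) converts it to the acid chloride F2. Slow addition of F2 to Et3N in refluxing toluene generates the isopropenyl(alkoxycarbonyl)ketene F3 in the flask. F3 should add across C10=C5 on the face of the tether, with the ketene carbonyl carbon (C6) going to the CH carbon C5 and the α-carbon C9 to the methyl-bearing C10, to give the cis-fused 2-vinylcyclobutanone lactone F4. The 1,3-acyl shift of this β,γ-unsaturated cyclobutanone (irradiation at about 300 nm in benzene, or heating) moves C6 from C9 to C7 and gives 12.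

2. Step 5. The vinyl diazo ester may close to a pyrazole before carbene transfer, or the carbenoid may insert into C–H bonds faster than it adds to the hindered trisubstituted alkene. The fallback uses an acceptor/acceptor diazo compound and adds the alkene carbon afterwards; it sets out from 6 and comes back at 10. Heating 6 with 2,2,6-trimethyl-4H-1,3-dioxin-4-one (xylene, 130 °C) should give the acetoacetate F5. Diazo transfer (p-ABSA, Et3N, MeCN) gives the stable diazoacetoacetate F6. Intramolecular cyclopropanation (Cu(acac)2, toluene, reflux) gives the acetyl cyclopropane lactone F7, with the same tether-controlled configuration at C5 and C10. Wittig methylenation of the ketone (Ph3P=CH2, THF), which leaves the lactone alone, gives 10.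

3. Step 10. The homoallylic C1 and C6 radicals may rearrange (3-exo closure onto C8=C9 followed by a 1,2-vinyl shift), or tin hydride may add to the diene before hydrogen transfer. The fallback removes both oxygens through hydrazones, without carbon radicals; it sets out from 12 and comes back at 16. Condensation of 12 with tosylhydrazine (EtOH, rt) should give the C6 tosylhydrazone F8. Catecholborane and then NaOAc reduce it, without base strong enough to epimerise C5, to the C6-methylene lactone F9. iBu2AlH (−78 °C) gives the lactol F10. Wittig methylenation gives the dienol F11, which carries only the C1 hydroxyl. Dess–Martin periodinane gives the C1 ketone F12; its α-carbon C10 is quaternary, so nothing can epimerise. Under Wolff–Kishner conditions (N2H4·H2O, KOH, diethylene glycol, 200 °C) the hydrazone F13 forms in the flask and loses nitrogen to give 16.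

**Further compounds**

F1 | step 6 | 3-methyl-2-({[(S)-2,4,4-trimethylcyclohex-2-en-1-yl]oxy}carbonyl)but-3-enoic acid (malonic half ester, both C9 epimers) | CC(=C)C(C(=O)O)C(=O)O[C@H]1CCC(C)(C)C=C1C
F2 | step 6 | acid chloride of F1 | CC(=C)C(C(=O)Cl)C(=O)O[C@H]1CCC(C)(C)C=C1C
F3 | step 6 | isopropenyl(alkoxycarbonyl)ketene, (S)-2,4,4-trimethylcyclohex-2-en-1-yl 3-methyl-2-(oxomethylidene)but-3-enoate (not isolated) | CC(=C)C(=C=O)C(=O)O[C@H]1CCC(C)(C)C=C1C
F4 | step 6 | 2-vinylcyclobutanone lactone (cyclobutanone C6(=O)–C5–C10–C9 cis-fused to ring A; isopropenyl and lactone carbonyl on C9; lactone closed onto O–C1) | O=C1O[C@H]2CCC(C)(C)[C@H]3C(=O)[C@]1(C(C)=C)[C@@]23C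
F5 | step 5 | (S)-2,4,4-trimethylcyclohex-2-en-1-yl 3-oxobutanoate | CC(=O)CC(=O)O[C@H]1CCC(C)(C)C=C1C
F6 | step 5 | (S)-2,4,4-trimethylcyclohex-2-en-1-yl 2-diazo-3-oxobutanoate | CC(=O)C(=[N+]=[N-])C(=O)O[C@H]1CCC(C)(C)C=C1C
F7 | step 5 | acetyl cyclopropane lactone, 4-acetyl-6,6,9-trimethyl-2-oxatricyclo[3.3.1.0(4,9)]nonan-3-one | O=C1O[C@H]2CCC(C)(C)[C@@H]3[C@@]2(C)[C@]13C(C)=O
F8 | step 10 | C6 tosylhydrazone of keto lactone 12 | O=C1O[C@H]2CCC(C)(C)[C@H]3C(=NNS(=O)(=O)c4ccc(C)cc4)CC(C)=C1[C@@]23C
F9 | step 10 | C6-methylene lactone (12 with CH2 at C6) | O=C1O[C@H]2CCC(C)(C)[C@H]3CCC(C)=C1[C@@]23C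
F10 | step 10 | lactol of F9 (C11 epimers) | OC1O[C@H]2CCC(C)(C)[C@H]3CCC(C)=C1[C@@]23C
F11 | step 10 | dienol, (1S,5R,10S)-1-hydroxy analogue of 16 | O[C@H]1CCC(C)(C)[C@H]2CCC(C)=C(C=C)[C@@]12C
F12 | step 10 | C1 ketone of the diene (1-oxo analogue of 16) | O=C1CCC(C)(C)[C@H]2CCC(C)=C(C=C)[C@@]12C
F13 | step 10 | hydrazone of F12 (formed in the flask) | NN=C1CCC(C)(C)[C@H]2CCC(C)=C(C=C)[C@@]12C
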